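**Retrosynthetic overview**
1. Target ⇐ diol 32 (allylic oxidation at C-3) ⇐ C9=C10 by aldol addition then dehydration, joining ethyl ketone 13 (C13) and polyenal 27 (C27).
2. 27 ⇐ C25 aldehyde 24 + two carbons (HWE, DIBAL-H, MnO2); 24 ⇐ allylic phosphonate 21 + C10-dial 22 (HWE); 21 ⇐ enol triflate 17 of TBS-actinol + enynol 18 (Sonogashira); C-3' is bought with actinol.
3. 13 ⇐ methyl (Z)-ester 9 ⇐ E1cB opening of butenolide 7, itself made by intramolecular Wittig closure of α-ketol 4 (from ketoisophorone); the lactone fixes the 6Z geometry.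
4. Rings: both carbocycles are bought and never built; the only ring formed is the temporary butenolide (step 3), opened again in step 5.

Assumption: 1, 14, 18 and 22 are bought; 4, 6, 7 and 10–13 are racemic at their one ring stereocentre, so 29–32 are C-3 epimer mixtures (carotenoid numbering) that converge in step 22, where C-3 becomes the ketone.

**Route**

Step 1
Reactants: 1 2,6,6-trimethylcyclohex-2-ene-1,4-dione (ketoisophorone)
Product: 2 7,9,9-trimethyl-1,4-dioxaspiro[4.5]dec-6-en-8-one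
Conditions: HOCH2CH2OH, p-TsOH (cat.), benzene, reflux, Dean–Stark
Reagents that add atoms: ethylene glycol (OCCO)
Why: Acid-catalysed ketalisation takes place only at the unhindered C-4 carbonyl, because the other carbonyl is flanked by the gem-dimethyl carbon and the methyl-bearing alkene carbon.

Step 2
Reactants: 2 7,9,9-trimethyl-1,4-dioxaspiro[4.5]dec-6-en-8-one
Product: 4 7-hydroxy-7,9,9-trimethyl-1,4-dioxaspiro[4.5]decan-8-one (racemic), via tertiary hydroperoxide 3 (not isolated)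
Conditions: Mn(dpm)3 (3 mol%), PhSiH3, O2 (1 atm), i-PrOH/CH2Cl2, 0 °C to rt; then P(OEt)3
Reagents that add atoms: dioxygen (O=O)
Why: Mukaiyama-type hydrogen-atom transfer to the enone β-carbon gives the tertiary α-keto radical, which traps O2 and is reduced to the α-ketol (Magnus α-hydroxylation of enones); the new centre is racemic and is destroyed in step 5.

Step 3
Reactants: 4 7-hydroxy-7,9,9-trimethyl-1,4-dioxaspiro[4.5]decan-8-one
Product: 6 6,6-ethylenedioxy-4,4,7a-trimethyl-5,6,7,7a-tetrahydro-1-benzofuran-2(4H)-one (dehydrololiolide ethylene ketal; racemic), via ester-stabilised ylide 5 (not isolated)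
Conditions: Ph3P=C=C=O (1.3 equiv), toluene, 110 °C
Reagents that add atoms: (triphenylphosphoranylidene)ketene (O=C=C=P(c1ccccc1)(c1ccccc1)c1ccccc1)
Why: The tertiary alcohol adds to the Bestmann ylide and the resulting ester ylide closes by intramolecular Wittig reaction on the neighbouring ketone, so the five-membered ring forces the acyl carbon cis to the methyl-bearing ring carbon across the new alkene (the later 6Z geometry).

Step 4
Reactants: 6 dehydrololiolide ethylene ketal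
Product: 7 4,4,7a-trimethyl-5,7a-dihydro-1-benzofuran-2,6(4H,7H)-dione (dehydrololiolide; racemic)
Conditions: 1 M aq. HCl, THF, rt
Reagents that add atoms: water (O)
Why: Mild acidic ketal hydrolysis frees the ring ketone while the butenolide is stable to dilute acid.

Step 5
Reactants: 7 dehydrololiolide
Product: 9 methyl (2Z)-(2,6,6-trimethyl-4-oxocyclohex-2-en-1-ylidene)acetate, via DBU-H carboxylate salt 8 (not isolated)
Conditions: DBU (1.2 equiv), MeCN, 0 °C to rt; then MeI (3 equiv), rt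
Reagents that add atoms: iodomethane (CI)
Why: E1cB β-elimination of the lactone carboxylate from the β-acyloxy ketone creates the ring enone while the exocyclic alkene keeps the cis arrangement set by the lactone, and O-methylation of the carboxylate stops re-closure.

Step 6
Reactants: 9 methyl (2Z)-(2,6,6-trimethyl-4-oxocyclohex-2-en-1-ylidene)acetate
Product: 10 methyl (2Z)-(4-hydroxy-2,6,6-trimethylcyclohex-2-en-1-ylidene)acetate (racemic)
Conditions: NaBH4, CeCl3·7H2O, MeOH, −20 °C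
Reagents that add atoms: none
Why: Luche reduction attacks the enone carbonyl 1,2 and leaves the dienoate, which removes the second enolisable ketone before the enolate chemistry; the racemic carbinol is re-oxidised in step 22.

Step 7
Reactants: 10 methyl (2Z)-(4-hydroxy-2,6,6-trimethylcyclohex-2-en-1-ylidene)acetate
Product: 11 methyl (2Z)-[4-(tert-butyldimethylsilyloxy)-2,6,6-trimethylcyclohex-2-en-1-ylidene]acetate
Conditions: TBSCl, imidazole, DMF, rt
Reagents that add atoms: tert-butyldimethylsilyl chloride (CC(C)(C)[Si](C)(C)Cl)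
Why: Standard silylation of an unhindered secondary allylic alcohol gives an ether stable to Grignard reagents and LDA.

Step 8
Reactants: 11 methyl (2Z)-[4-(tert-butyldimethylsilyloxy)-2,6,6-trimethylcyclohex-2-en-1-ylidene]acetate
Product: 12 (2Z)-2-[4-(tert-butyldimethylsilyloxy)-2,6,6-trimethylcyclohex-2-en-1-ylidene]-N-methoxy-N-methylacetamide
Conditions: MeNH(OMe)·HCl, i-PrMgCl, THF, −20 to 0 °C
Reagents that add atoms: N,O-dimethylhydroxylamine hydrochloride (CNOC.Cl)
Why: The magnesium amide formed in the flask converts the ester directly into the Weinreb amide (ester aminolysis) without touching the alkene geometry.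

Step 9
Reactants: 12 Weinreb amide
Product: 13 (1Z)-1-[4-(tert-butyldimethylsilyloxy)-2,6,6-trimethylcyclohex-2-en-1-ylidene]butan-2-one
Conditions: EtMgBr, THF, 0 °C; aq. NH4Cl
Reagents that add atoms: ethylmagnesium bromide (CC[Mg]Br)
Why: Weinreb ketone synthesis stops at the ketone through the stable magnesium chelate, and the fully substituted β-carbon rules out conjugate addition.

Step 10
Reactants: 14 (4R,6R)-4-hydroxy-2,2,6-trimethylcyclohexan-1-one (actinol)
Product: 15 (4R,6R)-4-(tert-butyldimethylsilyloxy)-2,2,6-trimethylcyclohexan-1-one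
Conditions: TBSCl, imidazole, DMF, rt
Reagents that add atoms: tert-butyldimethylsilyl chloride (CC(C)(C)[Si](C)(C)Cl)
Why: Standard silylation protects the carbinol that becomes C-3' without touching its configuration.

Step 11
Reactants: 15 (4R,6R)-4-(tert-butyldimethylsilyloxy)-2,2,6-trimethylcyclohexan-1-one
Product: 17 (4R)-4-(tert-butyldimethylsilyloxy)-2,6,6-trimethylcyclohex-1-en-1-yl trifluoromethanesulfonate, via lithium enolate 16 (not isolated)
Conditions: LDA, THF, −78 to 0 °C; then PhNTf2, −78 °C to rt; aq. NH4Cl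
Reagents that add atoms: N-phenylbis(trifluoromethanesulfonimide) (O=S(=O)(N(c1ccccc1)S(=O)(=O)C(F)(F)F)C(F)(F)F)
Why: The ketone has a single α-hydrogen, so enolisation and O-triflation are regiospecific; the methyl-bearing centre becomes sp2 and the silyloxy centre is untouched.

Step 12
Reactants: 17 enol triflate; 18 (2E)-3-methylpent-2-en-4-yn-1-ol
Product: 19 (2E)-5-[(4R)-4-(tert-butyldimethylsilyloxy)-2,6,6-trimethylcyclohex-1-en-1-yl]-3-methylpent-2-en-4-yn-1-ol
Conditions: Pd(PPh3)4 (5 mol%), CuI (10 mol%), i-Pr2NH, DMF, rt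
Reagents that add atoms: none
Why: Sonogashira coupling of a vinyl triflate with a terminal alkyne builds the ring–C≡C bond and keeps the E alkene of 18.

Step 13
Reactants: 19 C15 dienynol
Product: 20 (2E)-1-bromo-5-[(4R)-4-(tert-butyldimethylsilyloxy)-2,6,6-trimethylcyclohex-1-en-1-yl]-3-methylpent-2-en-4-yne
Conditions: CBr4, PPh3, CH2Cl2, 0 °C
Reagents that add atoms: carbon tetrabromide (BrC(Br)(Br)Br)
Why: Appel bromination is neutral, so the silyl ether survives, and substitution occurs at the primary allylic carbon.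

Step 14
Reactants: 20 C15 allylic bromide
Product: 21 diethyl [(2E)-5-[(4R)-4-(tert-butyldimethylsilyloxy)-2,6,6-trimethylcyclohex-1-en-1-yl]-3-methylpent-2-en-4-yn-1-yl]phosphonate
Conditions: P(OEt)3 (neat), 90 °C
Reagents that add atoms: triethyl phosphite (CCOP(OCC)OCC)
Why: Michaelis–Arbuzov reaction of a primary allylic bromide gives the phosphonate cleanly, with loss of bromoethane.

Step 15
Reactants: 21 C15 phosphonate; 22 (2E,4E,6E)-2,7-dimethylocta-2,4,6-trienedial (C10-dial)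
Product: 24 (2E,4E,6E,8E,10E)-13-[(4R)-4-(tert-butyldimethylsilyloxy)-2,6,6-trimethylcyclohex-1-en-1-yl]-2,7,11-trimethyltrideca-2,4,6,8,10-pentaen-12-ynal (C25 aldehyde), via sodium phosphonate carbanion 23 (not isolated)
Conditions: NaHMDS, THF, −78 °C; then added to 22 (3 equiv), THF, −78 to 0 °C
Reagents that add atoms: none
Why: Horner–Wadsworth–Emmons olefination with an allylic phosphonate carbanion gives the new disubstituted alkene E, and inverse addition to excess dial keeps it at mono-olefination.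

Step 16
Reactants: 24 C25 aldehyde
Product: 25 ethyl (2E,4E,6E,8E,10E,12E)-15-[(4R)-4-(tert-butyldimethylsilyloxy)-2,6,6-trimethylcyclohex-1-en-1-yl]-4,9,13-trimethylpentadeca-2,4,6,8,10,12-hexaen-14-ynoate (C27 ester)
Conditions: (EtO)2P(O)CH2CO2Et, NaH, THF, 0 °C to rt
Reagents that add atoms: triethyl phosphonoacetate (CCOC(=O)CP(=O)(OCC)OCC)
Why: Horner–Wadsworth–Emmons reaction of a stabilised phosphonoacetate with an enal is reliably E-selective.

Step 17
Reactants: 25 C27 ester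
Product: 26 (2E,4E,6E,8E,10E,12E)-15-[(4R)-4-(tert-butyldimethylsilyloxy)-2,6,6-trimethylcyclohex-1-en-1-yl]-4,9,13-trimethylpentadeca-2,4,6,8,10,12-hexaen-14-yn-1-ol
Conditions: DIBAL-H (2.5 equiv), CH2Cl2, −78 °C; Rochelle salt
Reagents that add atoms: none
Why: DIBAL-H reduces the conjugated ester 1,2 to the allylic alcohol without touching the polyene, alkyne or silyl ether.

Step 18
Reactants: 26 C27 allylic alcohol
Product: 27 (2E,4E,6E,8E,10E,12E)-15-[(4R)-4-(tert-butyldimethylsilyloxy)-2,6,6-trimethylcyclohex-1-en-1-yl]-4,9,13-trimethylpentadeca-2,4,6,8,10,12-hexaen-14-ynal (C27 aldehyde)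
Conditions: MnO2 (activated, 15 equiv), CH2Cl2, rt, dark
Reagents that add atoms: none
Why: MnO2 oxidises the primary allylic alcohol to the enal under neutral conditions.

Step 19
Reactants: 13 C13 ethyl ketone; 27 C27 aldehyde
Product: 29 (1Z,5E,7E,9E,11E,13E,15E)-1-[4-(tert-butyldimethylsilyloxy)-2,6,6-trimethylcyclohex-2-en-1-ylidene]-18-[(4R)-4-(tert-butyldimethylsilyloxy)-2,6,6-trimethylcyclohex-1-en-1-yl]-4-hydroxy-3,7,12,16-tetramethyloctadeca-5,7,9,11,13,15-hexaen-17-yn-2-one (aldol adduct; diastereomer mixture), via lithium enolate 28 (not isolated)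
Conditions: LDA (1.05 equiv), THF, −78 °C; then 27, −78 °C; aq. NH4Cl
Reagents that add atoms: none
Why: Directed aldol addition of the preformed lithium enolate, where 13 can enolise only at the ethyl CH2 and adds 1,2 to the enal; the two new centres form as a mixture and both become sp2 in step 20.

Step 20
Reactants: 29 aldol adduct
Product: 31 (1Z,3E,5E,7E,9E,11E,13E,15E)-1-[4-(tert-butyldimethylsilyloxy)-2,6,6-trimethylcyclohex-2-en-1-ylidene]-18-[(4R)-4-(tert-butyldimethylsilyloxy)-2,6,6-trimethylcyclohex-1-en-1-yl]-3,7,12,16-tetramethyloctadeca-3,5,7,9,11,13,15-heptaen-17-yn-2-one, via C-10 acetate 30 (not isolated)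
Conditions: Ac2O, Et3N, DMAP (cat.), CH2Cl2, 0 °C; then DBU, rt
Reagents that add atoms: none
Why: Acetylation followed by E1cB elimination gives the thermodynamically favoured E trisubstituted enone conjugated with the polyene, completing the aldol condensation.

Step 21
Reactants: 31 bis-silyl ether
Product: 32 (1Z,3E,5E,7E,9E,11E,13E,15E)-1-(4-hydroxy-2,6,6-trimethylcyclohex-2-en-1-ylidene)-18-[(4R)-4-hydroxy-2,6,6-trimethylcyclohex-1-en-1-yl]-3,7,12,16-tetramethyloctadeca-3,5,7,9,11,13,15-heptaen-17-yn-2-one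
Conditions: TBAF, AcOH (1:1), THF, rt
Reagents that add atoms: none
Why: Buffered fluoride cleaves both secondary silyl ethers without base-induced damage to the dienone.

Step 22
Reactants: 32 diol
Product: 33 (4Z)-4-[(3E,5E,7E,9E,11E,13E,15E)-18-[(4R)-4-hydroxy-2,6,6-trimethylcyclohex-1-en-1-yl]-3,7,12,16-tetramethyl-2-oxooctadeca-3,5,7,9,11,13,15-heptaen-17-yn-1-ylidene]-3,5,5-trimethylcyclohex-2-en-1-one (target)
Conditions: MnO2 (activated, 20 equiv), CH2Cl2, rt, dark
Reagents that add atoms: none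
Why: MnO2 oxidises only the allylic ring carbinol to the enone and leaves the non-allylic (R)-carbinol from actinol untouched, so the single stereocentre is never at risk.

**Compound list**
1 | 2,6,6-trimethylcyclohex-2-ene-1,4-dione (ketoisophorone) | CC1=CC(=O)CC(C)(C)C1=O | starting material
2 | 7,9,9-trimethyl-1,4-dioxaspiro[4.5]dec-6-en-8-one | CC1=CC2(OCCO2)CC(C)(C)C1=O | intermediate
3 | 7-hydroperoxy-7,9,9-trimethyl-1,4-dioxaspiro[4.5]decan-8-one | CC1(OO)CC2(OCCO2)CC(C)(C)C1=O | intermediate (not isolated)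
4 | 7-hydroxy-7,9,9-trimethyl-1,4-dioxaspiro[4.5]decan-8-one (racemic) | CC1(O)CC2(OCCO2)CC(C)(C)C1=O | intermediate
5 | 7,9,9-trimethyl-8-oxo-1,4-dioxaspiro[4.5]decan-7-yl (triphenylphosphoranylidene)acetate | CC1(OC(=O)C=P(c2ccccc2)(c2ccccc2)c2ccccc2)CC2(OCCO2)CC(C)(C)C1=O | intermediate (not isolated)
6 | 6,6-ethylenedioxy-4,4,7a-trimethyl-5,6,7,7a-tetrahydro-1-benzofuran-2(4H)-one (racemic) | CC12CC3(OCCO3)CC(C)(C)C1=CC(=O)O2 | intermediate
7 | 4,4,7a-trimethyl-5,7a-dihydro-1-benzofuran-2,6(4H,7H)-dione (dehydrololiolide; racemic) | CC12CC(=O)CC(C)(C)C1=CC(=O)O2 | intermediate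
8 | DBU-H (2Z)-(2,6,6-trimethyl-4-oxocyclohex-2-en-1-ylidene)acetate | CC1=CC(=O)CC(C)(C)/C1=C/C(=O)[O-].C1CCC2=[NH+]CCCN2CC1 | intermediate (not isolated)
9 | methyl (2Z)-(2,6,6-trimethyl-4-oxocyclohex-2-en-1-ylidene)acetate | CC1=CC(=O)CC(C)(C)/C1=C/C(=O)OC | intermediate
10 | methyl (2Z)-(4-hydroxy-2,6,6-trimethylcyclohex-2-en-1-ylidene)acetate (racemic) | CC1=CC(O)CC(C)(C)/C1=C/C(=O)OC | intermediate
11 | methyl (2Z)-[4-(tert-butyldimethylsilyloxy)-2,6,6-trimethylcyclohex-2-en-1-ylidene]acetate | CC1=CC(O[Si](C)(C)C(C)(C)C)CC(C)(C)/C1=C/C(=O)OC | intermediate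
12 | (2Z)-2-[4-(tert-butyldimethylsilyloxy)-2,6,6-trimethylcyclohex-2-en-1-ylidene]-N-methoxy-N-methylacetamide | CC1=CC(O[Si](C)(C)C(C)(C)C)CC(C)(C)/C1=C/C(=O)N(C)OC | intermediate
13 | (1Z)-1-[4-(tert-butyldimethylsilyloxy)-2,6,6-trimethylcyclohex-2-en-1-ylidene]butan-2-one | CC1=CC(O[Si](C)(C)C(C)(C)C)CC(C)(C)/C1=C/C(=O)CC | intermediate
14 | (4R,6R)-4-hydroxy-2,2,6-trimethylcyclohexan-1-one (actinol) | O=C1[C@H](C)C[C@@H](O)CC1(C)C | starting material
15 | (4R,6R)-4-(tert-butyldimethylsilyloxy)-2,2,6-trimethylcyclohexan-1-one | O=C1[C@H](C)C[C@@H](O[Si](C)(C)C(C)(C)C)CC1(C)C | intermediate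
16 | lithium (4R)-4-(tert-butyldimethylsilyloxy)-2,6,6-trimethylcyclohex-1-en-1-olate | [Li+].[O-]C1=C(C)C[C@@H](O[Si](C)(C)C(C)(C)C)CC1(C)C | intermediate (not isolated)
17 | (4R)-4-(tert-butyldimethylsilyloxy)-2,6,6-trimethylcyclohex-1-en-1-yl trifluoromethanesulfonate | O=S(=O)(OC1=C(C)C[C@@H](O[Si](C)(C)C(C)(C)C)CC1(C)C)C(F)(F)F | intermediate
18 | (2E)-3-methylpent-2-en-4-yn-1-ol | C#C/C(C)=C/CO | starting material
19 | (2E)-5-[(4R)-4-(tert-butyldimethylsilyloxy)-2,6,6-trimethylcyclohex-1-en-1-yl]-3-methylpent-2-en-4-yn-1-ol | OC/C=C(\C)C#CC1=C(C)C[C@@H](O[Si](C)(C)C(C)(C)C)CC1(C)C | intermediate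
20 | (2E)-1-bromo-5-[(4R)-4-(tert-butyldimethylsilyloxy)-2,6,6-trimethylcyclohex-1-en-1-yl]-3-methylpent-2-en-4-yne | BrC/C=C(\C)C#CC1=C(C)C[C@@H](O[Si](C)(C)C(C)(C)C)CC1(C)C | intermediate
21 | diethyl [(2E)-5-[(4R)-4-(tert-butyldimethylsilyloxy)-2,6,6-trimethylcyclohex-1-en-1-yl]-3-methylpent-2-en-4-yn-1-yl]phosphonate | CCOP(=O)(OCC)C/C=C(\C)C#CC1=C(C)C[C@@H](O[Si](C)(C)C(C)(C)C)CC1(C)C | intermediate
22 | (2E,4E,6E)-2,7-dimethylocta-2,4,6-trienedial (C10-dial) | O=C/C(C)=C/C=C/C=C(C)/C=O | starting material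
23 | sodium salt of the α-carbanion of 21 | [Na+].CCOP(=O)(OCC)[CH-]/C=C(\C)C#CC1=C(C)C[C@@H](O[Si](C)(C)C(C)(C)C)CC1(C)C | intermediate (not isolated)
24 | (2E,4E,6E,8E,10E)-13-[(4R)-4-(tert-butyldimethylsilyloxy)-2,6,6-trimethylcyclohex-1-en-1-yl]-2,7,11-trimethyltrideca-2,4,6,8,10-pentaen-12-ynal | O=C/C(C)=C/C=C/C=C(C)/C=C/C=C(\C)C#CC1=C(C)C[C@@H](O[Si](C)(C)C(C)(C)C)CC1(C)C | intermediate
25 | ethyl (2E,4E,6E,8E,10E,12E)-15-[(4R)-4-(tert-butyldimethylsilyloxy)-2,6,6-trimethylcyclohex-1-en-1-yl]-4,9,13-trimethylpentadeca-2,4,6,8,10,12-hexaen-14-ynoate | CCOC(=O)/C=C/C(C)=C/C=C/C=C(C)/C=C/C=C(\C)C#CC1=C(C)C[C@@H](O[Si](C)(C)C(C)(C)C)CC1(C)C | intermediate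
26 | (2E,4E,6E,8E,10E,12E)-15-[(4R)-4-(tert-butyldimethylsilyloxy)-2,6,6-trimethylcyclohex-1-en-1-yl]-4,9,13-trimethylpentadeca-2,4,6,8,10,12-hexaen-14-yn-1-ol | OC/C=C/C(C)=C/C=C/C=C(C)/C=C/C=C(\C)C#CC1=C(C)C[C@@H](O[Si](C)(C)C(C)(C)C)CC1(C)C | intermediate
27 | (2E,4E,6E,8E,10E,12E)-15-[(4R)-4-(tert-butyldimethylsilyloxy)-2,6,6-trimethylcyclohex-1-en-1-yl]-4,9,13-trimethylpentadeca-2,4,6,8,10,12-hexaen-14-ynal | O=C/C=C/C(C)=C/C=C/C=C(C)/C=C/C=C(\C)C#CC1=C(C)C[C@@H](O[Si](C)(C)C(C)(C)C)CC1(C)C | intermediate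
28 | lithium enolate of 13 (enolate geometry not defined) | CC1=CC(O[Si](C)(C)C(C)(C)C)CC(C)(C)/C1=C/C(O[Li])=CC | intermediate (not isolated)
29 | aldol adduct, 4-hydroxy-3-methyl-2-one (full name in step 19; mixture at the three sp3 centres of the left half) | CC1=CC(O[Si](C)(C)C(C)(C)C)CC(C)(C)/C1=C/C(=O)C(C)C(O)/C=C/C(C)=C/C=C/C=C(C)/C=C/C=C(\C)C#CC1=C(C)C[C@@H](O[Si](C)(C)C(C)(C)C)CC1(C)C | intermediate
30 | acetate of 29 at the new carbinol | CC1=CC(O[Si](C)(C)C(C)(C)C)CC(C)(C)/C1=C/C(=O)C(C)C(OC(C)=O)/C=C/C(C)=C/C=C/C=C(C)/C=C/C=C(\C)C#CC1=C(C)C[C@@H](O[Si](C)(C)C(C)(C)C)CC1(C)C | intermediate (not isolated)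
31 | bis-TBS ether of 32 (full name in step 20) | CC1=CC(O[Si](C)(C)C(C)(C)C)CC(C)(C)/C1=C/C(=O)/C(C)=C/C=C/C(C)=C/C=C/C=C(C)/C=C/C=C(\C)C#CC1=C(C)C[C@@H](O[Si](C)(C)C(C)(C)C)CC1(C)C | intermediate
32 | diol, ring carbinol in place of the ring ketone of the target (full name in step 21) | CC1=CC(O)CC(C)(C)/C1=C/C(=O)/C(C)=C/C=C/C(C)=C/C=C/C=C(C)/C=C/C=C(\C)C#CC1=C(C)C[C@@H](O)CC1(C)C | intermediate
33 | (4Z)-4-[(3E,5E,7E,9E,11E,13E,15E)-18-[(4R)-4-hydroxy-2,6,6-trimethylcyclohex-1-en-1-yl]-3,7,12,16-tetramethyl-2-oxooctadeca-3,5,7,9,11,13,15-heptaen-17-yn-1-ylidene]-3,5,5-trimethylcyclohex-2-en-1-one | CC1=CC(=O)CC(C)(C)/C1=C/C(=O)/C(C)=C/C=C/C(C)=C/C=C/C=C(C)/C=C/C=C(\C)C#CC1=C(C)C[C@@H](O)CC1(C)C | target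

**Totals**
Total step count: 22. Longest linear sequence: 13 steps (steps 1–9, then 19–22; the branch through steps 10–18 and 19–22 is equally long).

**Three steps most likely to fail**

Step 3 (intramolecular Wittig on a ketone next to a quaternary carbon). The fallback sets out from 4 and comes back at 6. The tertiary alcohol of 4 is acetylated (Ac2O, Et3N, DMAP, CH2Cl2, 40 °C) to 7,9,9-trimethyl-8-oxo-1,4-dioxaspiro[4.5]decan-7-yl acetate F1. LDA (THF, −78 °C) can enolise only the acetate, since the ketone has no α-hydrogen, and an intramolecular acetate aldol gives the cis-fused hydroxy lactone 6,6-ethylenedioxy-3a-hydroxy-4,4,7a-trimethylhexahydro-1-benzofuran-2(3H)-one F2. SOCl2/pyridine (0 °C) dehydrates it towards the lactone CH2, the only position with a β-hydrogen, and gives 6.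

Step 15 (mono-olefination of a symmetrical dial with the valuable phosphonate). The fallback sets out from 22 and comes back at 25. The statistical step is moved onto cheap material: 22 is treated with triethyl phosphonoacetate (1 equiv, NaH, THF, 0 °C; unreacted dial recovered) to give the mono-aldehyde ethyl (2E,4E,6E,8E)-4,9-dimethyl-10-oxodeca-2,4,6,8-tetraenoate F3. Carbanion 23 (from 21, NaHMDS, −78 °C) then reacts with this single aldehyde and gives 25 directly, so that 24 is bypassed.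

Step 19 (lithium enolate with a long, sensitive polyenal). The fallback sets out from 13 and comes back at 29. Ketone 13 is converted (TMSOTf, Et3N, CH2Cl2, 0 °C) into the isolable silyl enol ether tert-butyldimethyl{[3,5,5-trimethyl-4-[(1Z,2Z)-2-(trimethylsilyloxy)but-2-en-1-ylidene]cyclohex-2-en-1-yl]oxy}silane F4. This is added to 27 in a Mukaiyama aldol reaction (BF3·OEt2, CH2Cl2, −78 °C; aq. NaHCO3), which gives 29 without any strong base in contact with the polyenal.

**Further compounds**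
F1 | step 3 | 7,9,9-trimethyl-8-oxo-1,4-dioxaspiro[4.5]decan-7-yl acetate (racemic) | CC(=O)OC1(C)CC2(OCCO2)CC(C)(C)C1=O
F2 | step 3 | 6,6-ethylenedioxy-3a-hydroxy-4,4,7a-trimethylhexahydro-1-benzofuran-2(3H)-one (racemic, cis-fused) | CC12CC3(OCCO3)CC(C)(C)C1(O)CC(=O)O2
F3 | step 15 | ethyl (2E,4E,6E,8E)-4,9-dimethyl-10-oxodeca-2,4,6,8-tetraenoate | CCOC(=O)/C=C/C(C)=C/C=C/C=C(C)/C=O
F4 | step 19 | tert-butyldimethyl{[3,5,5-trimethyl-4-[(1Z,2Z)-2-(trimethylsilyloxy)but-2-en-1-ylidene]cyclohex-2-en-1-yl]oxy}silane | CC1=CC(O[Si](C)(C)C(C)(C)C)CC(C)(C)/C1=C/C(O[Si](C)(C)C)=C/C
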